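**Retrosynthetic overview**
- The last operations are chlorination at C5' and release of O4'-H from a benzyl ether; before them the depside ester bond C1'(=O)–O4 is cut into ring A acid 10 and ring B phenol 16.
- The plan rests on one structural match: C2'(O)–C3'(Me)–C4'(O)–C5'(H)–C6'(Me) of ring A is C2–C6 of 4-hydroxy-3,6-dimethyl-2-pyrone, so only C1' and its carboxyl carbon are missing and come from the enolate of tert-butyl acetate (bonds C1'–C2' and C1'–C6').
- Pyrone 4 comes from triacetic lactone by C3 methylation (sulfanylmethylation, then desulfurisation) and benzylation of the 4-oxygen.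
- Ring B is not built: methyl atratate gains the C5 methyl (formylation, hydrogenolysis) and the O2 methyl (behind a temporary 4-O-benzyl group).
- Ring order: ring A is the only ring constructed (pyrone to benzene, step 4); ring B is bought as an arene.

Key step: step 4

Remark: the target has no stereocentre; primed locants C1'–C6' denote the acyl ring A and unprimed C1–C6 the phenolic ring B. In 2,4-dihydroxybenzoates the 4-hydroxyl is assumed to be alkylated before the ester-chelated 2-hydroxyl.

**Route**

Step 1
Reactants: 1 4-hydroxy-6-methyl-2H-pyran-2-one (triacetic lactone)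
Product: 2 4-hydroxy-6-methyl-3-[(phenylsulfanyl)methyl]-2H-pyran-2-one
Conditions: (CH2O)n, PhSH, piperidine (cat.), AcOH (cat.), EtOH, 70 °C
Reagents that add atoms: formaldehyde (as paraformaldehyde), C=O; thiophenol, Sc1ccccc1
Why: Knoevenagel condensation at the nucleophilic C3 gives a 3-methylene pyrandione that thiophenol should trap by thia-Michael addition faster than a second pyrone can add, which suppresses the methylene-bis-pyrone dimer.

Step 2
Reactants: 2 4-hydroxy-6-methyl-3-[(phenylsulfanyl)methyl]-2H-pyran-2-one
Product: 3 4-hydroxy-3,6-dimethyl-2H-pyran-2-one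
Conditions: Raney Ni, EtOH, reflux
Reagents that add atoms: none
Why: Reductive desulfurisation with Raney nickel cleaves the C–S bond to leave the C3 methyl group, and a short reaction time should spare the conjugated pyrone double bonds.

Step 3
Reactants: 3 4-hydroxy-3,6-dimethyl-2H-pyran-2-one
Product: 4 4-(benzyloxy)-3,6-dimethyl-2H-pyran-2-one
Conditions: BnBr, K2CO3, acetone, reflux
Reagents that add atoms: benzyl bromide, BrCc1ccccc1
Why: Williamson-type O-alkylation of the vinylogous acid should favour the 4-oxygen, since C3 is blocked by the methyl group and the 4-alkoxy-2-pyrone is the more stable conjugated isomer.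

Step 4
Reactants: 4 4-(benzyloxy)-3,6-dimethyl-2H-pyran-2-one; 5 tert-butyl acetate
Product: 8 tert-butyl 4-(benzyloxy)-2-hydroxy-3,6-dimethylbenzoate, via open-chain diketo ester 6 (not isolated), via cyclic aldol adduct 7 (not isolated)
Conditions: 5 (3.5 equiv), LiN(iPr)2 (3.3 equiv), THF, −78 °C; then 4 added slowly, −78 → 0 °C; then MeOH, rt; aq. HCl work-up
Reagents that add atoms: none
Why: The lithium enolate of 5 adds in Claisen fashion to the lactone carbonyl C2 of 4 (bond C1'–C2'), and collapse of the tetrahedral adduct expels the ring oxygen as the enolate of a methyl ketone, so that the open chain 6 arises as its dianion once excess enolate has removed the β-keto ester proton. Methanol then returns the ketone, and the lithium methoxide so formed lets the β-keto ester carbon add to that ketone (bond C1'–C6') in a 6-(enolendo)-exo-trig aldol closure to 7, which loses water by E1cB elimination and enolises to the arene. The closest known reaction type is the attack of a lithiated carbanion at the lactone carbonyl of 4-methoxy-6-methyl-2-pyrone followed by ring opening and aldol aromatisation, together with the cyclisation of 3,5,7-triketo esters to resorcylates. The enol ether double bond of 6 keeps the geometry of the pyrone (E by the sequence rules, the two carbon termini cis), which holds nucleophile and ketone within reach; the two stereocentres of 7 are transient and vanish on dehydration. The step needs carbonyl addition to outrun proton abstraction from the C6 methyl group and conjugate addition at C6 or C4, which is addressed by slow addition of 4 to an excess of the hard lithium enolate at −78 °C and by the C4 benzyloxy donor that lowers the electrophilicity of the conjugate positions. The lactone oxygen ends as the free C2' hydroxyl and the benzyl ether marks O4', so the two oxygens stay differentiated.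

Step 5
Reactants: 8 tert-butyl 4-(benzyloxy)-2-hydroxy-3,6-dimethylbenzoate
Product: 9 tert-butyl 4-(benzyloxy)-2-methoxy-3,6-dimethylbenzoate
Conditions: MeI, K2CO3, DMF, 50 °C
Reagents that add atoms: iodomethane, CI
Why: Williamson methylation of the only free phenol, which needs DMF and gentle heating because it is chelated to the ester, while the tert-butyl ester is inert to carbonate.

Step 6
Reactants: 9 tert-butyl 4-(benzyloxy)-2-methoxy-3,6-dimethylbenzoate
Product: 10 4-(benzyloxy)-2-methoxy-3,6-dimethylbenzoic acid
Conditions: CF3CO2H, CH2Cl2, 0 °C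
Reagents that add atoms: none
Why: Acidolysis of the tert-butyl ester releases isobutene at 0 °C, where the aryl benzyl and methyl ethers should persist and the only free ring position C5', flanked by benzyloxy and methyl groups, should resist tert-butylation.

Step 7
Reactants: 11 methyl 2,4-dihydroxy-3,6-dimethylbenzoate (methyl atratate)
Product: 12 methyl 5-formyl-2,4-dihydroxy-3,6-dimethylbenzoate
Conditions: Cl2CHOMe, TiCl4, CH2Cl2, 0 °C → rt; aq. HCl
Reagents that add atoms: dichloromethyl methyl ether, COC(Cl)Cl; water, O
Why: Rieche formylation can only take place at C5, the single unsubstituted ring carbon, which is ortho to the 4-hydroxyl and para to the 2-hydroxyl.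

Step 8
Reactants: 12 methyl 5-formyl-2,4-dihydroxy-3,6-dimethylbenzoate
Product: 13 methyl 2,4-dihydroxy-3,5,6-trimethylbenzoate
Conditions: H2 (1 atm), 10% Pd/C, AcOH, HCl (cat.), rt
Reagents that add atoms: none
Why: Catalytic hydrogenolysis of an ortho-hydroxy aryl aldehyde proceeds through the benzylic alcohol, which the ortho and para hydroxyls help to ionise under acid, and should end at the methyl group.

Step 9
Reactants: 13 methyl 2,4-dihydroxy-3,5,6-trimethylbenzoate
Product: 14 methyl 4-(benzyloxy)-2-hydroxy-3,5,6-trimethylbenzoate
Conditions: BnBr (1.05 equiv), K2CO3, acetone, reflux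
Reagents that add atoms: benzyl bromide, BrCc1ccccc1
Why: In this Williamson etherification the 4-hydroxyl, para to the ester and free of hydrogen bonding, is more acidic and more nucleophilic than the chelated 2-hydroxyl, so one equivalent of benzyl bromide should react there.

Step 10
Reactants: 14 methyl 4-(benzyloxy)-2-hydroxy-3,5,6-trimethylbenzoate
Product: 15 methyl 4-(benzyloxy)-2-methoxy-3,5,6-trimethylbenzoate
Conditions: MeI, K2CO3, DMF, 50 °C
Reagents that add atoms: iodomethane, CI
Why: With O4 masked, Williamson methylation can only occur at the chelated 2-hydroxyl, which reacts in DMF on gentle heating.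

Step 11
Reactants: 15 methyl 4-(benzyloxy)-2-methoxy-3,5,6-trimethylbenzoate
Product: 16 methyl 4-hydroxy-2-methoxy-3,5,6-trimethylbenzoate
Conditions: H2 (1 atm), 10% Pd/C, EtOAc, rt
Reagents that add atoms: none
Why: Hydrogenolysis of the benzyl aryl ether over palladium frees the 4-hydroxyl and leaves the methyl ester and methyl ether untouched.

Step 12
Reactants: 10 4-(benzyloxy)-2-methoxy-3,6-dimethylbenzoic acid; 16 methyl 4-hydroxy-2-methoxy-3,5,6-trimethylbenzoate
Product: 17 methyl 4-{[4-(benzyloxy)-2-methoxy-3,6-dimethylbenzoyl]oxy}-2-methoxy-3,5,6-trimethylbenzoate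
Conditions: (CF3CO)2O, toluene, rt
Reagents that add atoms: none
Why: Esterification through the mixed trifluoroacetic anhydride, which for a 2,6-disubstituted donor-rich benzoic acid ionises to a linear aroylium ion that should tolerate the two ortho methyl groups of phenol 16 better than a tetrahedral acyl-transfer pathway.

Step 13
Reactants: 17 methyl 4-{[4-(benzyloxy)-2-methoxy-3,6-dimethylbenzoyl]oxy}-2-methoxy-3,5,6-trimethylbenzoate
Product: 18 methyl 4-[(4-hydroxy-2-methoxy-3,6-dimethylbenzoyl)oxy]-2-methoxy-3,5,6-trimethylbenzoate
Conditions: H2 (1 atm), 10% Pd/C, EtOAc, rt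
Reagents that add atoms: none
Why: Hydrogenolysis of the benzyl ether should spare the diaryl ester and is placed before chlorination so that no aryl chloride is exposed to hydrogen.

Step 14
Reactants: 18 methyl 4-[(4-hydroxy-2-methoxy-3,6-dimethylbenzoyl)oxy]-2-methoxy-3,5,6-trimethylbenzoate
Product: 19 methyl 4-[(3-chloro-4-hydroxy-6-methoxy-2,5-dimethylbenzoyl)oxy]-2-methoxy-3,5,6-trimethylbenzoate (target; chlorine at C5')
Conditions: SO2Cl2 (1.05 equiv), CH2Cl2/Et2O, 0 °C
Reagents that add atoms: sulfuryl chloride, O=S(=O)(Cl)Cl
Why: Electrophilic aromatic chlorination is directed to C5', the only unsubstituted ring carbon of the molecule, which is ortho to the free hydroxyl and para to the methoxy group, while ring B is fully substituted.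

**Compound list**
1 | 4-hydroxy-6-methyl-2H-pyran-2-one (triacetic lactone) | CC1=CC(O)=CC(=O)O1 | starting material
2 | 4-hydroxy-6-methyl-3-[(phenylsulfanyl)methyl]-2H-pyran-2-one | CC1=CC(O)=C(CSc2ccccc2)C(=O)O1 | intermediate
3 | 4-hydroxy-3,6-dimethyl-2H-pyran-2-one | CC1=CC(O)=C(C)C(=O)O1 | intermediate
4 | 4-(benzyloxy)-3,6-dimethyl-2H-pyran-2-one | CC1=CC(OCc2ccccc2)=C(C)C(=O)O1 | intermediate
5 | tert-butyl acetate | CC(=O)OC(C)(C)C | starting material
6 | tert-butyl (4E)-5-(benzyloxy)-4-methyl-3,7-dioxooct-4-enoate (formed as its lithium dienolate) | CC(=O)C/C(OCc1ccccc1)=C(/C)C(=O)CC(=O)OC(C)(C)C | intermediate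
7 | tert-butyl 4-(benzyloxy)-6-hydroxy-3,6-dimethyl-2-oxocyclohex-3-ene-1-carboxylate (racemic, mixture of diastereomers) | CC(C)(C)OC(=O)C1C(=O)C(C)=C(OCc2ccccc2)CC1(C)O | intermediate
8 | tert-butyl 4-(benzyloxy)-2-hydroxy-3,6-dimethylbenzoate | CC(C)(C)OC(=O)c1c(C)cc(OCc2ccccc2)c(C)c1O | intermediate
9 | tert-butyl 4-(benzyloxy)-2-methoxy-3,6-dimethylbenzoate | CC(C)(C)OC(=O)c1c(C)cc(OCc2ccccc2)c(C)c1OC | intermediate
10 | 4-(benzyloxy)-2-methoxy-3,6-dimethylbenzoic acid | COc1c(C)c(OCc2ccccc2)cc(C)c1C(=O)O | intermediate
11 | methyl 2,4-dihydroxy-3,6-dimethylbenzoate (methyl atratate) | COC(=O)c1c(C)cc(O)c(C)c1O | starting material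
12 | methyl 5-formyl-2,4-dihydroxy-3,6-dimethylbenzoate | COC(=O)c1c(C)c(C=O)c(O)c(C)c1O | intermediate
13 | methyl 2,4-dihydroxy-3,5,6-trimethylbenzoate | COC(=O)c1c(C)c(C)c(O)c(C)c1O | intermediate
14 | methyl 4-(benzyloxy)-2-hydroxy-3,5,6-trimethylbenzoate | COC(=O)c1c(C)c(C)c(OCc2ccccc2)c(C)c1O | intermediate
15 | methyl 4-(benzyloxy)-2-methoxy-3,5,6-trimethylbenzoate | COC(=O)c1c(C)c(C)c(OCc2ccccc2)c(C)c1OC | intermediate
16 | methyl 4-hydroxy-2-methoxy-3,5,6-trimethylbenzoate | COC(=O)c1c(C)c(C)c(O)c(C)c1OC | intermediate
17 | methyl 4-{[4-(benzyloxy)-2-methoxy-3,6-dimethylbenzoyl]oxy}-2-methoxy-3,5,6-trimethylbenzoate | COC(=O)c1c(C)c(C)c(OC(=O)c2c(C)cc(OCc3ccccc3)c(C)c2OC)c(C)c1OC | intermediate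
18 | methyl 4-[(4-hydroxy-2-methoxy-3,6-dimethylbenzoyl)oxy]-2-methoxy-3,5,6-trimethylbenzoate | COC(=O)c1c(C)c(C)c(OC(=O)c2c(C)cc(O)c(C)c2OC)c(C)c1OC | intermediate
19 | methyl 4-[(3-chloro-4-hydroxy-6-methoxy-2,5-dimethylbenzoyl)oxy]-2-methoxy-3,5,6-trimethylbenzoate | COC(=O)c1c(C)c(C)c(OC(=O)c2c(C)c(Cl)c(O)c(C)c2OC)c(C)c1OC | target

**Step count**
Total: 14 steps. Longest linear sequence: 9 steps (steps 1–6, then 12–14); the ring B branch (steps 7–11) joins at step 12.

**Steps most likely to fail**

Step 4. Proton transfer from the C6 methyl group of 4 to the ester enolate may outpace carbonyl addition and return or self-condense the pyrone. The opened chain may also re-close through oxygen to a pyranylidene acetate instead of undergoing the aldol closure. The fallback takes ring A from the aromatic pool. It sets out from 11, which is benzylated at O4 (BnBr, K2CO3, acetone, reflux) to methyl 4-(benzyloxy)-2-hydroxy-3,6-dimethylbenzoate F1. This is methylated at O2 (MeI, K2CO3, DMF, 50 °C) to methyl 4-(benzyloxy)-2-methoxy-3,6-dimethylbenzoate F2. The hindered methyl ester is then saponified (KOH, DMSO/H2O, 90 °C) and the route is rejoined at acid 10.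

Step 12. Acyl transfer between an acid and a phenol that each carry two ortho substituents may be slow. Friedel–Crafts self-acylation at C5' of the acid or trifluoroacetylation of the phenol could then take over. The fallback replaces acid-mediated aroylium transfer by base-mediated substitution on a discrete acyl chloride. It sets out from 10, which oxalyl chloride and catalytic DMF in CH2Cl2 convert into 4-(benzyloxy)-2-methoxy-3,6-dimethylbenzoyl chloride F3. This is added to the sodium phenoxide of 16 (NaH, THF, 0 °C to reflux) and the route is rejoined at 17.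

Step 14. The free, electron-rich phenol may be over-chlorinated. It may also suffer ipso attack at a methyl-bearing carbon with dearomatisation to a chlorocyclohexadienone, or radical chlorination of a benzylic methyl group. The fallback chlorinates the less activated benzyl ether and removes the benzyl group without hydrogen. It sets out from 17, which N-chlorosuccinimide with catalytic CF3CO2H in MeCN should chlorinate at C5' to methyl 4-{[4-(benzyloxy)-3-chloro-6-methoxy-2,5-dimethylbenzoyl]oxy}-2-methoxy-3,5,6-trimethylbenzoate F4. The benzyl ether is then cleaved with BCl3 and pentamethylbenzene in CH2Cl2 at −78 °C, where the methyl ethers and both esters should survive, and the route arrives at 19.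

**Further compounds**
F1 | step 4 | methyl 4-(benzyloxy)-2-hydroxy-3,6-dimethylbenzoate | COC(=O)c1c(C)cc(OCc2ccccc2)c(C)c1O
F2 | step 4 | methyl 4-(benzyloxy)-2-methoxy-3,6-dimethylbenzoate | COC(=O)c1c(C)cc(OCc2ccccc2)c(C)c1OC
F3 | step 12 | 4-(benzyloxy)-2-methoxy-3,6-dimethylbenzoyl chloride | COc1c(C)c(OCc2ccccc2)cc(C)c1C(Cl)=O
F4 | step 14 | methyl 4-{[4-(benzyloxy)-3-chloro-6-methoxy-2,5-dimethylbenzoyl]oxy}-2-methoxy-3,5,6-trimethylbenzoate | COC(=O)c1c(C)c(C)c(OC(=O)c2c(C)c(Cl)c(OCc3ccccc3)c(C)c2OC)c(C)c1OC
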